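The runs were generated by integration from invented constants; noise was put on by code.

Your first sample comes late for this flask: in the oak run 29.5 mM of target stands at 30 s, and the next 30 s adds 20.0 mM, so the curve is already bending when you first see it.

| flask | starting material | partner | target | time |
|---|---|---|---|---|
| oak | 150 mM | 300 mM |  |  |
| alder | 150 mM | 300 mM | 45.0 mM |  |
| birch | 300 mM | 300 mM |  |  |
| maple | 150 mM | 60.0 mM |  | 150 s |

| run | time / s | [target] / mM |
|---|---|---|
| oak run | 30 | 29.5 |
| oak run | 60 | 49.5 |
| oak run | 90 | 52.9 |
| oak run | 120 | 58.0 |
| oak run | 150 | 62.2 |
| alder run | 30 | 71.1 |
| alder run | 60 | 85.1 |
| alder run | 90 | 96.3 |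
| alder run | 120 | 99.8 |
| alder run | 150 | 93.8 |
| birch run | 30 | 55.0 |
| birch run | 60 | 83.4 |
| birch run | 90 | 96.4 |
| birch run | 120 | 109.1 |
| birch run | 150 | 111.8 |

(standard deviation of a reading: 2 mM)

1. how the opening rate goes with [starting material] round the charge of the oak run: the exponent of the rate at two percent of starting material gone to target (one fixed amount of target, the same in the runs compared)
2. target in the maple run at 150 s, as a share of the starting material charged

- Overall: starting material + partner -> target.
- Constant volume, constant temperature.
- A reading of a species includes what of it is bound.
- "The second partner" is partner.
- An order is taken over about fifteen percent of the charge, up and down.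

The plain way to the order in starting material compares first readings. The birch run holds twice the starting material of the oak run at the same partner, and its first reading is 1.86 times oak's, which gives an exponent of 0.899.

The second way reads the bend. Suppose each interval adds a fixed fraction of what the one before added. The fade is then the logarithm of first gain over second gain, divided by the interval; the opening rate follows, and the rate falls by the fade times the target made. Call the rate at 3.00 mM made the mark rate. The oak run gives a fade of 0.0130 s⁻¹ and a mark rate of 1.15 mM s⁻¹. The birch run gives 0.0220 s⁻¹ and 2.44 mM s⁻¹, so the exponent reads 1.09.

The two ways part, and the plain one cheats: birch fades faster than oak, and its first reading sits at a different amount made. So I commit to an order near one, read through a scatter of 2 mM per reading.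

For the maple run, partner is the limiting reagent, at 60.0 mM against 150 mM of starting material. The oak, alder and birch runs share 300 mM of partner, so I assume the first power and oak's fade, which gives 10.5 % of the starting material charged at 150 s.

The forecast gives 0.95 and 11.5 %, and adds: “The order in partner was never tested, so this carries some uncertainty.”

The flask gives 1.0 and 6.69 %.

    2 partner ⇌ reagent dimer, settled at all times (3.010 L mol⁻¹)
    starting material + reagent dimer → target + partner (0.1200 L mol⁻¹ s⁻¹)
    target + partner → side product (0.01300 L mol⁻¹ s⁻¹)
    starting material → decomposed substrate (0.004460 s⁻¹)

The mark rate read off the oak readings, 1.15 mM s⁻¹, stands beside a simulated 1.2 mM s⁻¹, and the same rule on the target made in the alder run reads 1.11 mM s⁻¹ beside a simulated 1.1 mM s⁻¹. The apparent order in partner early in the oak run is 1.4, above the first power, and the maple run lands below my 10.5 %. While reagent dimer turned starting material into target, target and partner went to side product at 0.0130 L mol⁻¹ s⁻¹. Over the same time starting material went to decomposed substrate at 0.00446 s⁻¹, a first-order time of 224 s.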